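**Retrosynthetic overview**
- The only stereocentre (C3, S) is set last, by enantioselective protonation of the chroman-4-one enolate released by palladium from a tris(allyl carbonate); the same step frees both phenols.
- The tris(allyl carbonate) comes from 1,4-hydride addition to 7,2'-dihydroxy-4'-methoxy-5'-prenylisoflavone and O-acylation (the oxidation-state change that isoflavone reductase makes).
- The prenyl group is put on by Stille coupling of the 5'-bromoisoflavone, after the oxidative step that a prenyl alkene would not survive.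
- Ring C is the only ring made (rings A and B are bought): one flask takes the chalcone to the flavanone (oxa-Michael), then through an oxidative 2,3-aryl shift to the isoflavone, in the order chalcone isomerase, isoflavone synthase, dehydratase.
- The chalcone comes from a Claisen–Schmidt condensation of MOM-protected 2,4-dihydroxyacetophenone with 5-bromo-4-methoxy-2-(methoxymethoxy)benzaldehyde.

The sense of induction with the PHOX ligand in step 8 is to be established on the first run.

**Step 1**
Reactants: 1 2-hydroxy-4-methoxybenzaldehyde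
Product: 2 5-bromo-2-hydroxy-4-methoxybenzaldehyde
Conditions: Br2 (1.05 equiv), CH2Cl2, 0 °C
Reagents that add atoms: bromine, BrBr
Why: Electrophilic aromatic bromination goes to C5, which is para to the hydroxyl and ortho to the methoxyl, because the other activated position (C3, between the two oxygens) is hindered.

**Step 2**
Reactants: 2 5-bromo-2-hydroxy-4-methoxybenzaldehyde
Product: 3 5-bromo-4-methoxy-2-(methoxymethoxy)benzaldehyde
Conditions: MOMCl (1.3 equiv), K2CO3, acetone, 0 °C to rt
Reagents that add atoms: chloromethyl methyl ether, COCCl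
Why: O-Alkylation of the phenoxide (MOM protection) masks the ring B phenol, which would otherwise give a flavylium salt in acid or be oxidised in step 5.

**Step 3**
Reactants: 4 2,4-dihydroxyacetophenone
Product: 5 1-[2-hydroxy-4-(methoxymethoxy)phenyl]ethanone
Conditions: MOMCl (1.1 equiv), K2CO3, acetone, rt
Reagents that add atoms: chloromethyl methyl ether, COCCl
Why: Regioselective O-alkylation (MOM protection) takes only the 4-OH, because the 2-OH is hydrogen-bonded to the ketone and stays free for the later ring closure.

**Step 4**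
Reactants: 3 5-bromo-4-methoxy-2-(methoxymethoxy)benzaldehyde; 5 1-[2-hydroxy-4-(methoxymethoxy)phenyl]ethanone
Product: 6 (E)-3-[5-bromo-4-methoxy-2-(methoxymethoxy)phenyl]-1-[2-hydroxy-4-(methoxymethoxy)phenyl]prop-2-en-1-one
Conditions: KOH (50% aq.), EtOH, rt, 48 h
Reagents that add atoms: none
Why: Claisen–Schmidt condensation (crossed aldol, then E1cB loss of water) gives the E-chalcone; MOM ethers and the aryl bromide are stable to ethanolic KOH.

**Step 5**
Reactants: 6 (E)-3-[5-bromo-4-methoxy-2-(methoxymethoxy)phenyl]-1-[2-hydroxy-4-(methoxymethoxy)phenyl]prop-2-en-1-one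
Product: 9 3-(5-bromo-2-hydroxy-4-methoxyphenyl)-7-hydroxy-4H-chromen-4-one, via flavanone 7 (not isolated), via bis-MOM isoflavone 8 (not isolated)
Conditions: Et3N (2 equiv), MeOH, 65 °C, then evaporate; PhI(OH)OTs (1.2 equiv), MeCN, 60 °C; then 3 M HCl, MeOH, 50 °C
Reagents that add atoms: none
Why: Base-mediated intramolecular oxa-Michael addition closes ring C to the racemic flavanone as chalcone isomerase does, the trivalent iodine reagent then iodinates the enol at C3 and the electron-rich 2,4-dioxygenated ring B shifts from C2 to C3 as iodobenzene leaves (oxidative 2,3-aryl migration of flavanones, the isoflavone synthase step; acetonitrile is used so that no ketal forms and ring contraction is suppressed), loss of the C3 proton from the C2 oxocarbenium ion gives the isoflavone, and acidic methanol finally cleaves both MOM acetals; the C2 stereocentre of 7 is racemic and is erased.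

**Step 6**
Reactants: 9 3-(5-bromo-2-hydroxy-4-methoxyphenyl)-7-hydroxy-4H-chromen-4-one; 10 tributyl(3-methylbut-2-en-1-yl)stannane
Product: 11 7-hydroxy-3-[2-hydroxy-4-methoxy-5-(3-methylbut-2-en-1-yl)phenyl]-4H-chromen-4-one
Conditions: 10 (2 equiv), Pd(PPh3)4 (5 mol %), DMF, 100 °C
Reagents that add atoms: none
Why: Stille cross-coupling (oxidative addition at C–Br, allyl transmetallation, reductive elimination at the less hindered primary terminus) gives the linear prenyl arene under neutral conditions that tolerate the free phenols and the chromone.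

**Step 7**
Reactants: 11 7-hydroxy-3-[2-hydroxy-4-methoxy-5-(3-methylbut-2-en-1-yl)phenyl]-4H-chromen-4-one
Product: 13 tris(allyl carbonate) of 3-[2-hydroxy-4-methoxy-5-(3-methylbut-2-en-1-yl)phenyl]-2H-chromene-4,7-diol, via trilithium enolate 12 (not isolated)
Conditions: LiBH(s-Bu)3 (L-Selectride, 3.3 equiv), THF, −78 to 0 °C; then TMEDA, allyl chloroformate (4 equiv), −78 °C to rt
Reagents that add atoms: allyl chloroformate, C=CCOC(=O)Cl
Why: The borohydride first deprotonates both phenols and then adds hydride 1,4 to the chromone (conjugate reduction), and the two phenoxides and the hindered aryl-stabilised enolate are O-acylated (reductive enolate trapping to an allyl enol carbonate); no stereocentre is formed and the prenyl alkene is inert.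

**Step 8**
Reactants: 13 tris(allyl carbonate) of 3-[2-hydroxy-4-methoxy-5-(3-methylbut-2-en-1-yl)phenyl]-2H-chromene-4,7-diol
Product: 15 (3S)-7-hydroxy-3-[2-hydroxy-4-methoxy-5-(3-methylbut-2-en-1-yl)phenyl]-2,3-dihydro-4H-chromen-4-one, via enolate 14 (not isolated)
Conditions: Pd2(dba)3 (5 mol %), t-Bu-PHOX (12.5 mol %, enantiomer chosen for the 3S configuration of 15), Meldrum's acid (5 equiv), 1,4-dioxane, 40 °C
Reagents that add atoms: none
Why: Palladium-catalysed decarboxylative asymmetric protonation: zerovalent palladium ionises all three allyl carbonates (Tsuji–Trost), CO2 is lost, Meldrum's acid takes up the allyl groups and delivers the C3 proton to one face of the enolate held by the chiral allylpalladium–PHOX cation, which sets the only stereocentre as (3S) in a weakly acidic medium that does not epimerise the α-aryl ketone.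

**Compound list**
1 | 2-hydroxy-4-methoxybenzaldehyde | COc1ccc(C=O)c(O)c1 | starting material
2 | 5-bromo-2-hydroxy-4-methoxybenzaldehyde | COc1cc(O)c(C=O)cc1Br | intermediate
3 | 5-bromo-4-methoxy-2-(methoxymethoxy)benzaldehyde | COCOc1cc(OC)c(Br)cc1C=O | intermediate
4 | 2,4-dihydroxyacetophenone | CC(=O)c1ccc(O)cc1O | starting material
5 | 1-[2-hydroxy-4-(methoxymethoxy)phenyl]ethanone | COCOc1ccc(C(C)=O)c(O)c1 | intermediate
6 | (E)-3-[5-bromo-4-methoxy-2-(methoxymethoxy)phenyl]-1-[2-hydroxy-4-(methoxymethoxy)phenyl]prop-2-en-1-one | COCOc1ccc(C(=O)/C=C/c2cc(Br)c(OC)cc2OCOC)c(O)c1 | intermediate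
7 | racemic 2-[5-bromo-4-methoxy-2-(methoxymethoxy)phenyl]-7-(methoxymethoxy)chroman-4-one (flavanone, not isolated) | COCOc1ccc2C(=O)CC(c3cc(Br)c(OC)cc3OCOC)Oc2c1 | intermediate
8 | 3-[5-bromo-4-methoxy-2-(methoxymethoxy)phenyl]-7-(methoxymethoxy)-4H-chromen-4-one (not isolated) | COCOc1ccc2c(c1)occ(-c3cc(Br)c(OC)cc3OCOC)c2=O | intermediate
9 | 3-(5-bromo-2-hydroxy-4-methoxyphenyl)-7-hydroxy-4H-chromen-4-one | COc1cc(O)c(-c2coc3cc(O)ccc3c2=O)cc1Br | intermediate
10 | tributyl(3-methylbut-2-en-1-yl)stannane | CCCC[Sn](CCCC)(CCCC)CC=C(C)C | starting material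
11 | 7-hydroxy-3-[2-hydroxy-4-methoxy-5-(3-methylbut-2-en-1-yl)phenyl]-4H-chromen-4-one | COc1cc(O)c(-c2coc3cc(O)ccc3c2=O)cc1CC=C(C)C | intermediate
12 | trilithium salt of the C4 enolate and 7,2'-bis(phenoxide) of 3-[2-hydroxy-4-methoxy-5-(3-methylbut-2-en-1-yl)phenyl]-2H-chromene-4,7-diol (not isolated) | [Li+].[Li+].[Li+].COc1cc([O-])c(C2=C([O-])c3ccc([O-])cc3OC2)cc1CC=C(C)C | intermediate
13 | tris(allyl carbonate) at the C4 enol oxygen, O7 and O2' of 3-[2-hydroxy-4-methoxy-5-(3-methylbut-2-en-1-yl)phenyl]-2H-chromene-4,7-diol | COc1cc(OC(=O)OCC=C)c(C2=C(OC(=O)OCC=C)c3ccc(OC(=O)OCC=C)cc3OC2)cc1CC=C(C)C | intermediate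
14 | C4 enolate of the target with both phenols free, ion-paired with the allylpalladium–PHOX cation (cation not drawn, not isolated) | COc1cc(O)c(C2=C([O-])c3ccc(O)cc3OC2)cc1CC=C(C)C | intermediate
15 | (3S)-7-hydroxy-3-[2-hydroxy-4-methoxy-5-(3-methylbut-2-en-1-yl)phenyl]-2,3-dihydro-4H-chromen-4-one | COc1cc(O)c([C@H]2COc3cc(O)ccc3C2=O)cc1CC=C(C)C | target

**Step count and risks**
Total steps: 8. Longest linear sequence: 7 (steps 1, 2, 4, 5, 6, 7, 8).

Most likely to fail, step 5. The chalcone–flavanone equilibrium may lie short of the flavanone. The C3 iodane may give flavone or α-tosyloxy ketone instead of the aryl shift. The TsOH released may also take off the ring B MOM group before the shift and expose an oxidisable phenol. The fallback sets out from 6 and comes back at 9. The aryl shift is run on the open-chain chalcone before any ring exists: 6 with PhI(OH)OTs in MeOH/CH(OMe)3 at room temperature, where MOM ethers are known to last, gives the racemic 1-[2-hydroxy-4-(methoxymethoxy)phenyl]-2-[5-bromo-4-methoxy-2-(methoxymethoxy)phenyl]-3,3-dimethoxypropan-1-one F1, which is isolated. Then 3 M HCl in MeOH at 50 °C closes ring C by attack of the free phenol on the acetal carbon, eliminates methanol and removes both MOM groups to give 9.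

Second, step 7. Hydride addition to an isoflavone that already carries two phenoxide charges may be slow, and acylation of a trianion can stop at partly acylated mixtures. The fallback sets out from 11 and comes back at 13. It separates reduction from enolate formation. A copper hydride conjugate reduction (Cu(OAc)2 5 mol %, 1,2-bis(diphenylphosphino)benzene, polymethylhydrosiloxane, t-BuOH, toluene, rt), which tolerates the phenols as proton sources, gives the racemic 7-hydroxy-3-[2-hydroxy-4-methoxy-5-(3-methylbut-2-en-1-yl)phenyl]chroman-4-one F2. This is isolated and then deprotonated three times with NaN(SiMe3)2 (3.3 equiv) in THF/TMEDA at −78 °C and acylated with allyl chloroformate to give 13.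

Third, step 8. The ortho substituent on ring B that steers the protonation is itself a carbonate being cleaved in the same flask, the freed phenols are internal proton donors, and the sense of induction is unverified; the enantiomeric excess may therefore be moderate (check by chiral HPLC, upgrade by recrystallisation, keep 15 away from base). The fallback sets out from 11 and comes back at 15, bypassing step 7 as well; it sets C3 by dynamic kinetic resolution instead of protonation.
- TBSCl and imidazole in DMF give 7-(tert-butyldimethylsilyloxy)-3-[2-(tert-butyldimethylsilyloxy)-4-methoxy-5-(3-methylbut-2-en-1-yl)phenyl]-4H-chromen-4-one F3.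
- Asymmetric transfer hydrogenation with RuCl[(S,S)-TsDPEN](p-cymene) (2 mol %) in HCO2H/Et3N (5:2) and EtOAc at 40 °C reduces the C2–C3 bond and then the ketone, with the C3 centre racemising under the amine, to give the cis (3S,4S)-isoflavan-4-ol bis-silyl ether F4.
- Dess–Martin periodinane with NaHCO3 in CH2Cl2 at 0 °C returns the ketone without touching C3, giving the (3S)-isoflavanone bis-silyl ether F5.
- KHF2 in MeOH at room temperature removes both aryl silyl ethers under weakly acidic conditions to give 15.

**Further compounds**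
F1 | step 5 | racemic 1-[2-hydroxy-4-(methoxymethoxy)phenyl]-2-[5-bromo-4-methoxy-2-(methoxymethoxy)phenyl]-3,3-dimethoxypropan-1-one | COCOc1ccc(C(=O)C(C(OC)OC)c2cc(Br)c(OC)cc2OCOC)c(O)c1
F2 | step 7 | racemic 7-hydroxy-3-[2-hydroxy-4-methoxy-5-(3-methylbut-2-en-1-yl)phenyl]chroman-4-one | COc1cc(O)c(C2COc3cc(O)ccc3C2=O)cc1CC=C(C)C
F3 | step 8 | 7-(tert-butyldimethylsilyloxy)-3-[2-(tert-butyldimethylsilyloxy)-4-methoxy-5-(3-methylbut-2-en-1-yl)phenyl]-4H-chromen-4-one | COc1cc(O[Si](C)(C)C(C)(C)C)c(-c2coc3cc(O[Si](C)(C)C(C)(C)C)ccc3c2=O)cc1CC=C(C)C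
F4 | step 8 | (3S,4S)-7-(tert-butyldimethylsilyloxy)-3-[2-(tert-butyldimethylsilyloxy)-4-methoxy-5-(3-methylbut-2-en-1-yl)phenyl]chroman-4-ol (3,4-cis) | COc1cc(O[Si](C)(C)C(C)(C)C)c([C@H]2COc3cc(O[Si](C)(C)C(C)(C)C)ccc3[C@H]2O)cc1CC=C(C)C
F5 | step 8 | (3S)-7-(tert-butyldimethylsilyloxy)-3-[2-(tert-butyldimethylsilyloxy)-4-methoxy-5-(3-methylbut-2-en-1-yl)phenyl]chroman-4-one | COc1cc(O[Si](C)(C)C(C)(C)C)c([C@H]2COc3cc(O[Si](C)(C)C(C)(C)C)ccc3C2=O)cc1CC=C(C)C
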